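**Retrosynthetic overview**
- Target 18 comes from the quaternary β-keto ester 16 by ester acidolysis and loss of CO2. Compound 16 comes from chromone ester 13 and unprotected catechol 14 by anodic formation of the C2–C1′ bond.
- Enabling feature: in ring C, the C3–OH/C2=C3 enol next to C4=O is a carbon nucleophile at C2, and a temporary CO2t-Bu on C2 turns it into a β-keto ester enolate. Ring B is a benzene-1,2-diol whose o-quinone accepts carbon nucleophiles at C4, which is C1′ of a 3′,4′-dihydroxyphenyl group.
- The CO2t-Bu group also holds the adduct at the non-enolisable chromane-3,4-dione level, so no easily oxidised flavonol is present while current flows.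
- Ring A: O5 and O8 are para to each other, so the 5,8-dimethoxy pair is taken to the quinone and then the quinol. Only the non-chelated 8-OH is then acetylated, and the 7-OMe is carried from the start.
- Ring order: ring A is bought (1), ring C is closed in step 3 (Claisen condensation/cyclodehydration), and ring B is bought (14) and attached in step 7.

Key step: step 7

Remark: the target is planar and has no stereocentre, so it is a single achiral compound. The only stereocentre of the route (C2 of 16 and 17) is temporary, is made racemic and is erased in step 8.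

Step 1
Reactants: 1 1,2,3,5-tetramethoxybenzene; 2 N,2-dimethoxy-N-methylacetamide
Product: 4 2-methoxy-1-(2,3,4,6-tetramethoxyphenyl)ethan-1-one, via aryllithium 3 (not isolated)
Conditions: n-BuLi (1.1 equiv), THF, 0 °C to rt; then 2, −78 °C to 0 °C; 1 M HCl quench
Reagents that add atoms: none
Why: Directed ortho-metalation at one of the two equivalent C–H positions (each flanked by two OMe groups) followed by a Weinreb ketone synthesis should give the ketone without over-addition, and it avoids a Friedel–Crafts acylation, in which methoxyacetyl chloride would lose CO under Lewis acids.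

Step 2
Reactants: 4 2-methoxy-1-(2,3,4,6-tetramethoxyphenyl)ethan-1-one
Product: 5 1-(2-hydroxy-3,4,6-trimethoxyphenyl)-2-methoxyethan-1-one
Conditions: BCl3 (1.1 equiv), CH2Cl2, −78 °C to −10 °C; H2O work-up
Reagents that add atoms: none
Why: Chelation-controlled Lewis-acid ether cleavage (BCl3 ortho-demethylation) should take the 2-OMe, which is squeezed between the carbonyl and the 3-OMe, is twisted out of conjugation and is therefore the most Lewis basic, in preference to the unhindered 6-OMe, the 4-OMe and the aliphatic OMe.

Step 3
Reactants: 5 1-(2-hydroxy-3,4,6-trimethoxyphenyl)-2-methoxyethan-1-one; 6 di-tert-butyl oxalate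
Product: 9 tert-butyl 3,5,7,8-tetramethoxy-4-oxo-4H-chromene-2-carboxylate, via hemiketal 7 (not isolated), via hemiketal mesylate 8 (not isolated)
Conditions: t-BuOK (3 equiv), THF, 0 °C to rt; AcOH quench, extraction; crude 7, MsCl (1.3 equiv), Et3N (3 equiv), CH2Cl2, 0 °C to rt
Reagents that add atoms: none
Why: Crossed Claisen condensation of the ketone dianion with the non-enolisable oxalate (the classical chromone-2-carboxylate synthesis) lets the only free phenol close onto the new α-keto ester carbonyl, and an E1cB loss of mesylate replaces the usual hot mineral acid so that the tert-butyl ester survives.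

Step 4
Reactants: 9 tert-butyl 3,5,7,8-tetramethoxy-4-oxo-4H-chromene-2-carboxylate
Product: 11 tert-butyl 5,8-dihydroxy-3,7-dimethoxy-4-oxo-4H-chromene-2-carboxylate, via chromone-5,8-quinone 10 (not isolated)
Conditions: CAN (2.5 equiv), MeCN/H2O 2:1, 0 °C, short contact; extraction into EtOAc, shaking with aq Na2S2O4 under N2
Reagents that add atoms: water, O
Why: CAN oxidative demethylation converts the para-related 5-OMe/8-OMe pair into the p-quinone, as known for 5,8-dimethoxychromones, while the 7-OMe has no para partner and stays, and dithionite then reduces the quinone to the quinol.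

Step 5
Reactants: 11 tert-butyl 5,8-dihydroxy-3,7-dimethoxy-4-oxo-4H-chromene-2-carboxylate
Product: 12 tert-butyl 8-acetoxy-5-hydroxy-3,7-dimethoxy-4-oxo-4H-chromene-2-carboxylate
Conditions: Ac2O (1.05 equiv), pyridine, CH2Cl2, 0 °C, N2
Reagents that add atoms: acetic anhydride, CC(=O)OC(C)=O
Why: In this chemoselective O-acetylation the 5-OH is locked in a six-membered hydrogen bond to C4=O and is a poor nucleophile, so one equivalent of anhydride should acylate only the free 8-OH, with O3 masked as its methyl ether.

Step 6
Reactants: 12 tert-butyl 8-acetoxy-5-hydroxy-3,7-dimethoxy-4-oxo-4H-chromene-2-carboxylate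
Product: 13 tert-butyl 8-acetoxy-3,5-dihydroxy-7-methoxy-4-oxo-4H-chromene-2-carboxylate
Conditions: LiBr (4 equiv), MeCN, 60 °C; 0.5 M HCl work-up
Reagents that add atoms: none
Why: Chelation-assisted SN2 O-demethylation, known for 3-methoxy-4-pyridinone-2-carboxamides, should work because Li+ held between O3, C4=O and the ester C=O makes the 3-oxide a carboxylate-like leaving group for bromide attack on its methyl group, whereas the aryl 7-OMe, the tert-butyl ester (no SN2 site) and the aryl acetate should not react.

Step 7
Reactants: 13 tert-butyl 8-acetoxy-3,5-dihydroxy-7-methoxy-4-oxo-4H-chromene-2-carboxylate; 14 catechol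
Product: 16 tert-butyl (±)-8-acetoxy-2-(3,4-dihydroxyphenyl)-5-hydroxy-7-methoxy-3,4-dioxochromane-2-carboxylate, via o-benzoquinone 15 (not isolated)
Conditions: graphite-felt anode, Pt cathode, divided cell (Nafion), +0.40 V vs Ag/AgCl, 2.1 F per mol of 14; 13 (1.0 equiv), 14 (1.1 equiv), 0.2 M Na phosphate buffer pH 6.5/MeCN 1:1, N2, rt
Reagents that add atoms: none
Why: Proposed new method: at a potential where only 14 is electroactive the anode converts it (−2 e−, −2 H+) into o-benzoquinone 15, and the enolate of 13, which is the enol form of a cyclic α-aryloxy β-keto ester and should be largely ionised at pH 6.5, adds through C2 in a Michael (1,4) fashion to C4 of 15, after which tautomerisation rearomatises ring B so that the new bond ends para to one OH and meta to the other, that is at C1′ of a 3′,4′-dihydroxyphenyl group, while the protons are reduced to H2 at the cathode. The closest known reaction types are the EC-type anodic (or laccase/O2) oxidation of catechols in the presence of 1,3-dicarbonyl carbon nucleophiles, which includes 2-substituted cyclic β-keto esters that give quaternary α-(3,4-dihydroxyphenyl) carbons, and the addition of tert-butyl β-keto esters to quinones; what is new is the donor, a 3-hydroxy-γ-pyrone that gives up its cyclic conjugation, a cost that the aromatisation of the quinone should more than repay. No ring is closed in this step. The one new stereocentre, C2, is formed as a racemate without any control element, on purpose, because step 8 returns it to sp2. The step needs C4 over C3 attack on 15 (normal for carbon nucleophiles and reinforced by the bulk of the tertiary donor), C over O attack (normal for β-keto ester enolates with this soft acceptor), no attack from ring A (C6 is deactivated by the C4 carbonyl and the 8-acetate) and, above all, no over-oxidation, which the CO2t-Bu group secures: it blocks C2 so that 16 cannot enolise to an easily oxidised flavonol, and it places the new catechol on a carbon that carries three acceptors (O1, C3=O, ester), so that 16 should be oxidised only beyond the potential applied. The divided cell keeps the reducible 3,4-dione away from the cathode, and pH 6.5 at rt spares the aryl acetate and the tert-butyl ester.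

Step 8
Reactants: 16 tert-butyl (±)-8-acetoxy-2-(3,4-dihydroxyphenyl)-5-hydroxy-7-methoxy-3,4-dioxochromane-2-carboxylate
Product: 18 gossypetin 7-methyl ether 8-acetate (8-acetoxy-2-(3,4-dihydroxyphenyl)-3,5-dihydroxy-7-methoxy-4H-chromen-4-one), via β-keto acid 17 (not isolated)
Conditions: TFA/CH2Cl2 1:2, 0 °C to rt, N2 sweep; then 35 °C until gas evolution ends
Reagents that add atoms: none
Why: Acidolysis of the tert-butyl ester (E1 loss of isobutene) gives a β-keto acid that should decarboxylate through the six-membered transition state onto the C3 carbonyl, and the enol so formed is the 3-hydroxy-γ-pyrone of the target, so the activating group and the temporary stereocentre vanish together while the aryl acetate, methyl ether and catechol tolerate anhydrous TFA.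

**Compound list**
1 | 1,2,3,5-tetramethoxybenzene | COc1cc(OC)c(OC)c(OC)c1 | starting material
2 | N,2-dimethoxy-N-methylacetamide | COCC(=O)N(C)OC | starting material
3 | (2,3,4,6-tetramethoxyphenyl)lithium | [Li]c1c(OC)cc(OC)c(OC)c1OC | intermediate
4 | 2-methoxy-1-(2,3,4,6-tetramethoxyphenyl)ethan-1-one | COCC(=O)c1c(OC)cc(OC)c(OC)c1OC | intermediate
5 | 1-(2-hydroxy-3,4,6-trimethoxyphenyl)-2-methoxyethan-1-one | COCC(=O)c1c(OC)cc(OC)c(OC)c1O | intermediate
6 | di-tert-butyl oxalate | CC(C)(C)OC(=O)C(=O)OC(C)(C)C | starting material
7 | tert-butyl 2-hydroxy-3,5,7,8-tetramethoxy-4-oxochromane-2-carboxylate (mixture of diastereomers, racemic) | COC1C(=O)c2c(OC)cc(OC)c(OC)c2OC1(O)C(=O)OC(C)(C)C | intermediate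
8 | tert-butyl 3,5,7,8-tetramethoxy-2-(methylsulfonyloxy)-4-oxochromane-2-carboxylate (mixture of diastereomers, racemic) | COC1C(=O)c2c(OC)cc(OC)c(OC)c2OC1(OS(C)(=O)=O)C(=O)OC(C)(C)C | intermediate
9 | tert-butyl 3,5,7,8-tetramethoxy-4-oxo-4H-chromene-2-carboxylate | COc1cc(OC)c2c(=O)c(OC)c(C(=O)OC(C)(C)C)oc2c1OC | intermediate
10 | tert-butyl 3,7-dimethoxy-4,5,8-trioxo-5,8-dihydro-4H-chromene-2-carboxylate | COC1=CC(=O)C2=C(OC(C(=O)OC(C)(C)C)=C(OC)C2=O)C1=O | intermediate
11 | tert-butyl 5,8-dihydroxy-3,7-dimethoxy-4-oxo-4H-chromene-2-carboxylate | COc1cc(O)c2c(=O)c(OC)c(C(=O)OC(C)(C)C)oc2c1O | intermediate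
12 | tert-butyl 8-acetoxy-5-hydroxy-3,7-dimethoxy-4-oxo-4H-chromene-2-carboxylate | COc1cc(O)c2c(=O)c(OC)c(C(=O)OC(C)(C)C)oc2c1OC(C)=O | intermediate
13 | tert-butyl 8-acetoxy-3,5-dihydroxy-7-methoxy-4-oxo-4H-chromene-2-carboxylate | COc1cc(O)c2c(=O)c(O)c(C(=O)OC(C)(C)C)oc2c1OC(C)=O | intermediate
14 | catechol (benzene-1,2-diol) | Oc1ccccc1O | starting material
15 | o-benzoquinone | O=C1C=CC=CC1=O | intermediate
16 | tert-butyl (±)-8-acetoxy-2-(3,4-dihydroxyphenyl)-5-hydroxy-7-methoxy-3,4-dioxochromane-2-carboxylate (racemic) | COc1cc(O)c2C(=O)C(=O)C(C(=O)OC(C)(C)C)(c3ccc(O)c(O)c3)Oc2c1OC(C)=O | intermediate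
17 | (±)-8-acetoxy-2-(3,4-dihydroxyphenyl)-5-hydroxy-7-methoxy-3,4-dioxochromane-2-carboxylic acid (racemic) | COc1cc(O)c2C(=O)C(=O)C(C(=O)O)(c3ccc(O)c(O)c3)Oc2c1OC(C)=O | intermediate
18 | gossypetin 7-methyl ether 8-acetate (achiral) | COc1cc(O)c2c(=O)c(O)c(-c3ccc(O)c(O)c3)oc2c1OC(C)=O | target

Total step count: 8. Longest linear sequence: 8 steps (1 to 18).

**Steps most likely to fail**

1. Step 7 (Proposed new method).
   - What may go wrong: the fully substituted C2 may add too slowly, so that the quinone is lost by self-condensation or hydroxylation. Attack may also occur through the enolate oxygen, or the adduct may be oxidised further and take up a second donor.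
   - Fallback: it sets out from 13 and comes back at 18. It makes the same bond by ligand coupling at lead(IV), the Pinhey arylation of β-keto esters, which is known chemistry. Commercial 3,4-bis(benzyloxy)phenylboronic acid is converted with Pb(OAc)4 and catalytic Hg(OAc)2 in CHCl3 into [3,4-bis(benzyloxy)phenyl]lead triacetate F1. This reagent should arylate 13 at C2 in CHCl3/pyridine at 40 °C to give tert-butyl (±)-8-acetoxy-2-[3,4-bis(benzyloxy)phenyl]-5-hydroxy-7-methoxy-3,4-dioxochromane-2-carboxylate F2. TFA/CH2Cl2 then leads, through (±)-8-acetoxy-2-[3,4-bis(benzyloxy)phenyl]-5-hydroxy-7-methoxy-3,4-dioxochromane-2-carboxylic acid F3, to 8-acetoxy-2-[3,4-bis(benzyloxy)phenyl]-3,5-dihydroxy-7-methoxy-4H-chromen-4-one F4. Hydrogenolysis (H2, Pd/C, EtOAc) gives 18.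

2. Step 3.
   - What may go wrong: acylation by the hindered oxalate may be sluggish. Mesylation may take place on the phenol or enol of the ring-opened tautomer instead of the hemiketal, or the tert-butyl ester may be lost during dehydration.
   - Fallback: it sets out from 5 and comes back at 9. The ring is built under the standard acidic conditions and the ester is exchanged afterwards. Diethyl oxalate/NaOEt/EtOH followed by hot ethanolic HCl gives ethyl 3,5,7,8-tetramethoxy-4-oxo-4H-chromene-2-carboxylate F5. Hydrolysis with 6 M HCl/AcOH gives 3,5,7,8-tetramethoxy-4-oxo-4H-chromene-2-carboxylic acid F6. tert-Butyl 2,2,2-trichloroacetimidate in CH2Cl2/cyclohexane at rt then gives 9.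

3. Step 2.
   - What may go wrong: the ether cleavage may occur at the other ortho-methoxy group (C6), which would lead to the wrong ring-A pattern after ring closure, or the aliphatic methyl ether may be lost through five-membered chelation.
   - Fallback: it sets out from 4 and comes back at 5. Selective cleavage is replaced by selective re-alkylation. Excess BCl3 (2.5 equiv, CH2Cl2, −78 °C to 0 °C) removes both chelating ortho-methyl groups to give 1-(2,6-dihydroxy-3,4-dimethoxyphenyl)-2-methoxyethan-1-one F7. One equivalent of MeI with K2CO3 in acetone should then methylate the unhindered 6-OH in preference to the 2-OH, which is flanked by the 3-OMe, and so give 5.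

**Further compounds**
F1 | step 7 | [3,4-bis(benzyloxy)phenyl]lead triacetate | CC(=O)O[Pb](OC(C)=O)(OC(C)=O)c1ccc(OCc2ccccc2)c(OCc2ccccc2)c1
F2 | step 7 | tert-butyl (±)-8-acetoxy-2-[3,4-bis(benzyloxy)phenyl]-5-hydroxy-7-methoxy-3,4-dioxochromane-2-carboxylate (racemic) | COc1cc(O)c2C(=O)C(=O)C(C(=O)OC(C)(C)C)(c3ccc(OCc4ccccc4)c(OCc4ccccc4)c3)Oc2c1OC(C)=O
F3 | step 7 | (±)-8-acetoxy-2-[3,4-bis(benzyloxy)phenyl]-5-hydroxy-7-methoxy-3,4-dioxochromane-2-carboxylic acid (racemic) | COc1cc(O)c2C(=O)C(=O)C(C(=O)O)(c3ccc(OCc4ccccc4)c(OCc4ccccc4)c3)Oc2c1OC(C)=O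
F4 | step 7 | 8-acetoxy-2-[3,4-bis(benzyloxy)phenyl]-3,5-dihydroxy-7-methoxy-4H-chromen-4-one | COc1cc(O)c2c(=O)c(O)c(-c3ccc(OCc4ccccc4)c(OCc4ccccc4)c3)oc2c1OC(C)=O
F5 | step 3 | ethyl 3,5,7,8-tetramethoxy-4-oxo-4H-chromene-2-carboxylate | CCOC(=O)c1oc2c(OC)c(OC)cc(OC)c2c(=O)c1OC
F6 | step 3 | 3,5,7,8-tetramethoxy-4-oxo-4H-chromene-2-carboxylic acid | COc1cc(OC)c2c(=O)c(OC)c(C(=O)O)oc2c1OC
F7 | step 2 | 1-(2,6-dihydroxy-3,4-dimethoxyphenyl)-2-methoxyethan-1-one | COCC(=O)c1c(O)cc(OC)c(OC)c1O
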